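The reading was due at 15 min, and the winter run was all I had, so I wanted one constant to carry from it to every flask.

| setting | winter | north-east | west | south-west | south-east | south |
|---|---|---|---|---|---|---|
| electrophile | 0.055 M | 0.10 M | 0.15 M | 0.050 M | 0.025 M | 0.050 M |
| nucleophile | 0.050 M | 0.0120 M | 0.0250 M | 0.0500 M | 0.150 M | 0.0500 M |
| free base | 0.10 M | 0.0500 M | 0.0300 M | 0.100 M | 0.0300 M | 0.0250 M |
| remark | run made earlier |  |  |  |  |  |
| time |  | 15 min | 15 min | 15 min | 15 min | 15 min |

winter run (percent of the electrophile charged)

| time / min | product / % | electrophile / % |
|---|---|---|
| 1.50 | 9.7 | 88.8 |
| 3.00 | 16.4 | 84.4 |
| 5.00 | 24.6 | 75.7 |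
| 6.00 | 27.4 | 71.8 |
| 8.00 | 35.4 | 65.8 |
| 10.0 | 37.9 | 62.0 |

(standard deviation of a reading: 1 percentage point)

- a reading or a percentage of product counts all its forms, free or not
- no earlier run changes the charge of free base; that part of a forecast is a guess

* the flasks put in order of amount of product, in percent of the electrophile charged, best first, at 15 min (north-east / west / south-west / south-east / south)
* the amount of product, in percent of the electrophile charged of the flask you put first, at 15 min
* the amount of product, in percent of the electrophile charged of the flask you put last, at 15 min

At its last reading, 10.0 min, the winter run held 62.0% electrophile and 37.9% product, together 99.9%, so I took each electrophile lost as one product formed and one nucleophile spent. For rate = k[electrophile][nucleophile] with charges a and b, the closed form is ln(b[electrophile]/(a[nucleophile])) = (a − b)kt. That gave k = 1.26 /M/min, the second-order constant, meaning rate per unit of [electrophile][nucleophile]. It is a reading and carries the scatter.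

I reckoned south-east first. Its nucleophile stands in excess, so the pseudo-first-order shortcut, with [nucleophile] held at its charge, leaves exp(−k[nucleophile]t) = 5.81% electrophile. The weak link is that held [nucleophile], since the reaction can take 16.7% of the nucleophile charged. The closed form repairs it: 7.90% electrophile left, so 92.1% product.

With equal charges, south-west gives 48.7%. West gives 15.4% and north-east 9.97%, with nucleophile the limiting reagent in both. I put south just below south-west, and that is a guess: its free base charge is lower, and no run tests free base.

The forecast gave south-east > south-west > south > west > north-east, with 89% and 9.7%, its top figure below mine since “I shade the top figure down for this risk”.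

The flasks came out south-east > south-west > south > west > north-east, with south-east at 91.7% and north-east at 10.0%.

    electrophile + nucleophile → acid set free + product (k = 1.35 /M/min)
    nucleophile + acid set free ⇌ protonated nucleophile, settled at all times (K = 3700 /M)
    acid set free + free base ⇌ salt of the base, settled at all times (K = 12000 /M)
    free base + product ⇌ idle adduct, settled at all times (K = 13.3 /M)

South-east fell short of full conversion because of the time allowed: at 15.0 min it held 91.7% product and 8.27% electrophile, and the same flask left until 150 min held 100% product. The same k and closed form, applied to a flask like south-east but charged with 0.037 M nucleophile, give 44.1% product, and that flask held 44.2% at 15.0 min.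

(Readings and results stem from a simulated flask for substances that don't exist, noise included.)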